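The ash run held more target than isomer of the product at 6.00 h, 2.5% against 2.1%, and less at 10.0 h, 3.0% against 4.7%. I turned the question round and asked what target would need in order to lead the flask at 2.5 d.

| flask | solid substrate | remark | time |
|---|---|---|---|
| ash | 1.2 M | run made earlier |  |
| flask | 0.62 M |  | 2.5 d |

ash run (percent of the solid substrate charged)

| time / h | target / % | isomer of the product / % | solid substrate / % |
|---|---|---|---|
| 1.33 | 0.7 | 0.1 | 97.7 |
| 4.00 | 2.1 | 1.0 | 94.1 |
| 6.00 | 2.5 | 2.1 | 91.5 |
| 10.0 | 3.0 | 4.7 | 88.0 |
| 15.0 | 3.5 | 8.0 | 83.8 |
| 20.0 | 3.4 | 11.4 | 80.3 |

(scatter of a reading: 0.3 percentage points)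

- the analysis behind the earlier runs scatters by 0.3 percentage points, standard deviation
- at the start none of the solid substrate is in solution
- a reading or a percentage of target counts all its forms, free or not

* ratio of target to isomer of the product at 50 min
* ratio of target to isomer of the product at 6.0 h
* ratio of target to isomer of the product at 2.5 d
* which of target and isomer of the product there is more of at 2.5 d

Interpolating, I read the two as equal in the ash run at 6.76 h. I carried this crossing time, the hour at which [target] equals [isomer of the product]. For target to lead, the crossing would have to lie beyond 2.5 d, which is 0.948 powers of ten later than my reading.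

In the last two ash readings, at 15.0 h and 20.0 h, target read level, 3.5% then 3.4%, while isomer of the product grew from 8.0% to 11.4%. So I took [target]/[isomer of the product] ≈ crossing time/time, one power of ten down per power of ten in time. At 20.0 h this gave 0.338, and the readings gave 0.298.

I took the rule to need solid present. Ash solid substrate fell by 0.00960 M h⁻¹, which I assumed to be a zero-order feed, the same at any charge. By this reckoning the flask's charge lasted 64.6 h, just past 60 h. I committed to a ratio of 0.113 at 2.5 d.

The forecast gave 10, 1.2 and 0.09, with isomer of the product ahead, holding that “Absolute concentrations should therefore match in the flask at early times”. The flask gave 10.9, 1.22 and 0.105, with isomer of the product ahead, 72.0% against 7.56% of target.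

    solid substrate ⇌ starting material, rate k1*(cs1 - [starting material]) while solid is left; crystals form when [starting material] > cs1 (solubility = 0.100 M, k = 0.00389 min⁻¹)
    crystals ⇌ target, rate k2*(cs2 - [target]) while solid is left; crystals form when [target] > cs2 (solubility = 0.590 M, k = 0.779 min⁻¹)
    target ⇌ isomer of the product (K = 27.0, k = 0.00383 min⁻¹)
    starting material ⇌ target (K = 0.690, k = 0.113 min⁻¹)

My ratio of 0.113 stood against the flask's 0.105, and the flask still held 9.29% of solid substrate at 2.50 d. The neighbour flask, charged with 0.37 M, lasted 38.5 h by the same reckoning, short of 60 h. So the rule should not have held there at the end. At 6.0 h its ratio was 1.22, like the flask's. At 2.5 d it held 0% of solid substrate, and its ratio was 0.0452, 0.397 powers of ten below the rule. Its target stood at 4.07% and its isomer of the product at 90.0%.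

(Readings and results are simulated on assumed constants.)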